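**Target:** methyl 2-[(3R,4R)-3-hydroxy-6-oxo-4-geranylgeranylcyclohex-1-en-1-yl]acetate, with OH and side chain cis. "Geranylgeranyl" means (2E,6E,10E)-3,7,11,15-tetramethylhexadeca-2,6,10,14-tetraen-1-yl throughout.

## Retrosynthetic overview

- The cis carbinol is made last by stereoinvertive C–O bond formation (Mitsunobu) on the trans γ-hydroxy enone, because every oxygenation next to the side chain occurs anti to it.
- The trans γ-hydroxy enone comes from an α'-hydroxy vinylogous ester by 1,2-reduction and Stork–Danheiser transposition; its C–O bond comes from a Rubottom oxidation.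
- The chiral vinylogous ester comes from a prochiral 2,5-disubstituted cyclohexane-1,3-dione by a catalytic enantioselective desymmetrising etherification (C–O bond; proposed new step; sets the side-chain stereocentre).
- The dione comes from C-alkylation (methyl bromoacetate) of 5-geranylgeranylcyclohexane-1,3-dione, itself from Birch reduction of the resorcinol dimethyl ether made by aryl Grignard/geranylgeranyl bromide coupling.
- Rings: the single carbocycle is the benzene ring of 1-bromo-3,5-dimethoxybenzene, dearomatised; no ring is built de novo.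

Assumption: commercial all-E geranylgeraniol is accepted as the polyprenyl source, and the catalyst antipode in step 5 is the one that screening shows to give the 4R series.

## Route

Step 1
Reactants: 1 (2E,6E,10E)-geranylgeraniol
Product: 2 (2E,6E,10E)-geranylgeranyl bromide
Conditions: PBr3 (0.4 equiv), Et2O, −10 °C, used crude
Reagents that add atoms: phosphorus tribromide, BrP(Br)Br
Why: SN2 displacement of the phosphite ester of a primary allylic alcohol at low temperature gives the bromide with the 2E geometry intact.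

Step 2
Reactants: 3 1-bromo-3,5-dimethoxybenzene; 2 geranylgeranyl bromide
Product: 5 1,3-dimethoxy-5-geranylgeranylbenzene, via 3,5-dimethoxyphenylmagnesium bromide 4 (not isolated)
Conditions: Mg, THF, 40 °C; then 2, CuBr·SMe2 (5 mol%), THF, −20 → 0 °C
Reagents that add atoms: none
Why: Copper-catalysed aryl Grignard/allylic bromide coupling occurs at the primary carbon because the other allyl terminus is fully substituted, so the linear E-prenyl arene results.

Step 3
Reactants: 5 1,3-dimethoxy-5-geranylgeranylbenzene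
Product: 7 5-geranylgeranylcyclohexane-1,3-dione, via 1,5-dimethoxy-3-geranylgeranylcyclohexa-1,4-diene 6 (not isolated)
Conditions: Li, NH3(l), THF, t-BuOH, −78 → −33 °C; NH4Cl; then 1 M HCl, THF, rt
Reagents that add atoms: water, O
Why: Birch reduction of a resorcinol dimethyl ether gives the 2,5-dihydro bis(enol ether) (isolated trisubstituted alkenes are inert to Li/NH3), and mild acid hydrolysis unmasks the 1,3-dione.

Step 4
Reactants: 7 5-geranylgeranylcyclohexane-1,3-dione; 8 methyl bromoacetate
Product: 9 methyl 2-(2,6-dioxo-4-geranylgeranylcyclohexyl)acetate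
Conditions: NaOMe (1.05 equiv), MeOH–THF, 0 → 50 °C
Reagents that add atoms: none
Why: SN2 C-alkylation of the cyclic 1,3-dione enolate with an α-bromo ester, favoured over O-alkylation in a protic medium, gives an achiral dione whose two carbonyl groups are enantiotopic.

Step 5
Reactants: 9 methyl 2-(2,6-dioxo-4-geranylgeranylcyclohexyl)acetate; 10 benzyl alcohol
Product: 11 methyl 2-[(4R)-2-(benzyloxy)-6-oxo-4-geranylgeranylcyclohex-1-en-1-yl]acetate
Conditions: 3,3'-bis(2,4,6-triisopropylphenyl)-1,1'-binaphthyl-2,2'-diyl N-triflylphosphoramide (10 mol%, whichever enantiomer leads to the 4R series), 5 Å molecular sieves, toluene, 40 °C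
Reagents that add atoms: none
Why: Proposed new method: a chiral Brønsted acid ion-pairs with the rapidly tautomerising enol of 9, benzyl alcohol adds to one of the two enantiotopic carbonyl carbons inside the chiral pocket (C–O bond formation) and water is lost, so the prochiral ring carbon carrying the side chain becomes the 4R stereocentre in a fully dynamic desymmetrisation (no 50% limit); the closest known reactions are achiral acid-catalysed vinylogous ester formation from cyclohexane-1,3-diones and chiral phosphoric acid-catalysed desymmetrising condensations of prochiral cyclic ketones and diones with N-nucleophiles.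

Step 6
Reactants: 11 methyl 2-[(4R)-2-(benzyloxy)-6-oxo-4-geranylgeranylcyclohex-1-en-1-yl]acetate
Product: 14 methyl 2-[(4R,5S)-2-(benzyloxy)-5-hydroxy-6-oxo-4-geranylgeranylcyclohex-1-en-1-yl]acetate, via trimethylsilyl dienol ether 12 (not isolated), via silyloxy ketone 13 (not isolated)
Conditions: TMSOTf (1.2 equiv), Et3N, CH2Cl2, −78 → 0 °C; then 3-chloroperbenzoic acid (1.0 equiv), NaHCO3, CH2Cl2, −78 °C; then aq. citric acid, THF, 0 °C
Reagents that add atoms: 3-chloroperbenzoic acid, OOC(=O)c1cccc(Cl)c1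
Why: Soft enolisation silylates the ketone toward its only α-CH2 without touching the ester, and Rubottom oxidation of the electron-rich silyloxy diene terminus outpaces epoxidation of the chain alkenes and occurs anti to the adjacent side chain, giving the trans alcohol (new centre 5S).

Step 7
Reactants: 14 methyl 2-[(4R,5S)-2-(benzyloxy)-5-hydroxy-6-oxo-4-geranylgeranylcyclohex-1-en-1-yl]acetate
Product: 16 methyl 2-[(3S,4R)-3-hydroxy-6-oxo-4-geranylgeranylcyclohex-1-en-1-yl]acetate, via allylic diol 15 (not isolated)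
Conditions: NaBH4, CeCl3·7H2O, MeOH, −40 → 0 °C; then 1 M HCl, THF, 0 °C
Reagents that add atoms: water, O
Why: Luche 1,2-reduction of the vinylogous ester carbonyl (methyl ester untouched) followed by acid-promoted Stork–Danheiser transposition (ionisation of the allylic alcohol, hydrolysis of the benzyloxy-stabilised cation) gives the γ-hydroxy enone without touching either stereocentre.

Step 8
Reactants: 16 methyl 2-[(3S,4R)-3-hydroxy-6-oxo-4-geranylgeranylcyclohex-1-en-1-yl]acetate
Product: 18 methyl 2-[(3R,4R)-3-hydroxy-6-oxo-4-geranylgeranylcyclohex-1-en-1-yl]acetate, via cis formate ester 17 (not isolated)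
Conditions: PPh3, diisopropyl azodicarboxylate, HCO2H, THF, −20 → 0 °C; then MeOH, KHCO3 (cat.), 0 °C
Reagents that add atoms: formic acid, OC=O
Why: Mitsunobu reaction (SN2 displacement of the allylic oxyphosphonium by formate) inverts the carbinol to the cis 3R,4R configuration, and the formate is methanolysed under near-neutral conditions that avoid dehydration to the phenol.

## Compound list

1 | (2E,6E,10E)-geranylgeraniol | OC/C=C(\C)CC/C=C(\C)CC/C=C(\C)CCC=C(C)C | starting material
2 | (2E,6E,10E)-geranylgeranyl bromide | BrC/C=C(\C)CC/C=C(\C)CC/C=C(\C)CCC=C(C)C | intermediate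
3 | 1-bromo-3,5-dimethoxybenzene | COc1cc(Br)cc(OC)c1 | starting material
4 | 3,5-dimethoxyphenylmagnesium bromide | COc1cc(OC)cc([Mg]Br)c1 | intermediate
5 | 1,3-dimethoxy-5-geranylgeranylbenzene | COc1cc(OC)cc(C/C=C(\C)CC/C=C(\C)CC/C=C(\C)CCC=C(C)C)c1 | intermediate
6 | 1,5-dimethoxy-3-geranylgeranylcyclohexa-1,4-diene | COC1=CC(C/C=C(\C)CC/C=C(\C)CC/C=C(\C)CCC=C(C)C)C=C(OC)C1 | intermediate
7 | 5-geranylgeranylcyclohexane-1,3-dione | O=C1CC(C/C=C(\C)CC/C=C(\C)CC/C=C(\C)CCC=C(C)C)CC(=O)C1 | intermediate
8 | methyl bromoacetate | COC(=O)CBr | starting material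
9 | methyl 2-(2,6-dioxo-4-geranylgeranylcyclohexyl)acetate (drawn as diketone; largely enolised; achiral) | COC(=O)CC1C(=O)CC(C/C=C(\C)CC/C=C(\C)CC/C=C(\C)CCC=C(C)C)CC1=O | intermediate
10 | benzyl alcohol | OCc1ccccc1 | starting material
11 | methyl 2-[(4R)-2-(benzyloxy)-6-oxo-4-geranylgeranylcyclohex-1-en-1-yl]acetate | COC(=O)CC1=C(OCc2ccccc2)C[C@@H](C/C=C(\C)CC/C=C(\C)CC/C=C(\C)CCC=C(C)C)CC1=O | intermediate
12 | methyl 2-[(4R)-2-(benzyloxy)-4-geranylgeranyl-6-(trimethylsilyloxy)cyclohexa-1,5-dien-1-yl]acetate | COC(=O)CC1=C(OCc2ccccc2)C[C@@H](C/C=C(\C)CC/C=C(\C)CC/C=C(\C)CCC=C(C)C)C=C1O[Si](C)(C)C | intermediate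
13 | methyl 2-[(4R,5S)-2-(benzyloxy)-6-oxo-4-geranylgeranyl-5-(trimethylsilyloxy)cyclohex-1-en-1-yl]acetate | COC(=O)CC1=C(OCc2ccccc2)C[C@@H](C/C=C(\C)CC/C=C(\C)CC/C=C(\C)CCC=C(C)C)[C@H](O[Si](C)(C)C)C1=O | intermediate
14 | methyl 2-[(4R,5S)-2-(benzyloxy)-5-hydroxy-6-oxo-4-geranylgeranylcyclohex-1-en-1-yl]acetate (OH trans to side chain) | COC(=O)CC1=C(OCc2ccccc2)C[C@@H](C/C=C(\C)CC/C=C(\C)CC/C=C(\C)CCC=C(C)C)[C@H](O)C1=O | intermediate
15 | methyl 2-[(4R,5S)-2-(benzyloxy)-5,6-dihydroxy-4-geranylgeranylcyclohex-1-en-1-yl]acetate (mixture at C-6) | COC(=O)CC1=C(OCc2ccccc2)C[C@@H](C/C=C(\C)CC/C=C(\C)CC/C=C(\C)CCC=C(C)C)[C@H](O)C1O | intermediate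
16 | methyl 2-[(3S,4R)-3-hydroxy-6-oxo-4-geranylgeranylcyclohex-1-en-1-yl]acetate (trans) | COC(=O)CC1=C[C@@H](O)[C@H](C/C=C(\C)CC/C=C(\C)CC/C=C(\C)CCC=C(C)C)CC1=O | intermediate
17 | methyl 2-[(3R,4R)-3-(formyloxy)-6-oxo-4-geranylgeranylcyclohex-1-en-1-yl]acetate | COC(=O)CC1=C[C@H](OC=O)[C@H](C/C=C(\C)CC/C=C(\C)CC/C=C(\C)CCC=C(C)C)CC1=O | intermediate
18 | methyl 2-[(3R,4R)-3-hydroxy-6-oxo-4-geranylgeranylcyclohex-1-en-1-yl]acetate (cis; CNP0274044.1) | COC(=O)CC1=C[C@H](O)[C@H](C/C=C(\C)CC/C=C(\C)CC/C=C(\C)CCC=C(C)C)CC1=O | target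

## Step count and risk

Total steps: 8. Longest linear sequence: 8 steps (from 1; compounds 3, 8 and 10 are commercial and enter directly).

**Step 5 (proposed new desymmetrisation).** The risks are low enantioselectivity because the stereocentre is remote from the reacting carbonyls, slow etherification with a weak chiral acid, and competing enol-lactone formation from the side-chain ester. The fallback uses known chemistry and sets out from 9. p-Toluenesulfonic acid-catalysed etherification with 10 (toluene, Dean–Stark) gives racemic 11, which is resolved by preparative chiral-phase chromatography into 11 and its mirror image methyl 2-[(4S)-2-(benzyloxy)-6-oxo-4-geranylgeranylcyclohex-1-en-1-yl]acetate F1. Because 9 is achiral, F1 is hydrolysed (1 M HCl, THF) back to 9 and recycled. The fallback comes back to the route at 11.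

**Step 6 (Rubottom oxidation).** The risks are partial epoxidation of the four chain alkenes, enolisation at the other ring CH2 under soft conditions, and an incomplete trans preference. The fallback sets out from 11 and avoids both silyl enol ether and peracid. Direct α'-acetoxylation with Mn(OAc)3 in benzene at reflux (through the manganese enolate) gives the trans acetate methyl 2-[(4R,5S)-5-acetoxy-2-(benzyloxy)-6-oxo-4-geranylgeranylcyclohex-1-en-1-yl]acetate F2. Methanolysis (K2CO3, MeOH, 0 °C; any epimerisation favours the wanted trans isomer) brings it back to the route at 14.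

**Step 8 (Mitsunobu inversion of the γ-hydroxy enone).** The risks are elimination of the activated alcohol followed by aromatisation to the phenol, and slow SN2 next to the branched ring carbon. The fallback moves the inversion to the ketone stage and sets out from 14.
- MsCl/Et3N gives the mesylate methyl 2-[(4R,5S)-2-(benzyloxy)-5-(methanesulfonyloxy)-6-oxo-4-geranylgeranylcyclohex-1-en-1-yl]acetate F3.
- CsOAc/18-crown-6 in toluene at 50 °C displaces it with inversion (SN2 accelerated by the adjacent carbonyl) to the cis acetate methyl 2-[(4R,5R)-5-acetoxy-2-(benzyloxy)-6-oxo-4-geranylgeranylcyclohex-1-en-1-yl]acetate F4.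
- NaBH4/CeCl3·7H2O then 1 M HCl gives, through the diol monoacetate methyl 2-[(4R,5R)-5-acetoxy-2-(benzyloxy)-6-hydroxy-4-geranylgeranylcyclohex-1-en-1-yl]acetate F5, the cis γ-acetoxy enone methyl 2-[(3R,4R)-3-acetoxy-6-oxo-4-geranylgeranylcyclohex-1-en-1-yl]acetate F6.
- Lipase B from Candida antarctica in pH 7 phosphate buffer/MTBE removes the acetate under neutral conditions, and the fallback comes back to the route at 18.

## Further compounds

F1 | step 5 | methyl 2-[(4S)-2-(benzyloxy)-6-oxo-4-geranylgeranylcyclohex-1-en-1-yl]acetate | COC(=O)CC1=C(OCc2ccccc2)C[C@H](C/C=C(\C)CC/C=C(\C)CC/C=C(\C)CCC=C(C)C)CC1=O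
F2 | step 6 | methyl 2-[(4R,5S)-5-acetoxy-2-(benzyloxy)-6-oxo-4-geranylgeranylcyclohex-1-en-1-yl]acetate | COC(=O)CC1=C(OCc2ccccc2)C[C@@H](C/C=C(\C)CC/C=C(\C)CC/C=C(\C)CCC=C(C)C)[C@H](OC(C)=O)C1=O
F3 | step 8 | methyl 2-[(4R,5S)-2-(benzyloxy)-5-(methanesulfonyloxy)-6-oxo-4-geranylgeranylcyclohex-1-en-1-yl]acetate | COC(=O)CC1=C(OCc2ccccc2)C[C@@H](C/C=C(\C)CC/C=C(\C)CC/C=C(\C)CCC=C(C)C)[C@H](OS(C)(=O)=O)C1=O
F4 | step 8 | methyl 2-[(4R,5R)-5-acetoxy-2-(benzyloxy)-6-oxo-4-geranylgeranylcyclohex-1-en-1-yl]acetate | COC(=O)CC1=C(OCc2ccccc2)C[C@@H](C/C=C(\C)CC/C=C(\C)CC/C=C(\C)CCC=C(C)C)[C@@H](OC(C)=O)C1=O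
F5 | step 8 | methyl 2-[(4R,5R)-5-acetoxy-2-(benzyloxy)-6-hydroxy-4-geranylgeranylcyclohex-1-en-1-yl]acetate (mixture at C-6) | COC(=O)CC1=C(OCc2ccccc2)C[C@@H](C/C=C(\C)CC/C=C(\C)CC/C=C(\C)CCC=C(C)C)[C@@H](OC(C)=O)C1O
F6 | step 8 | methyl 2-[(3R,4R)-3-acetoxy-6-oxo-4-geranylgeranylcyclohex-1-en-1-yl]acetate | COC(=O)CC1=C[C@H](OC(C)=O)[C@H](C/C=C(\C)CC/C=C(\C)CC/C=C(\C)CCC=C(C)C)CC1=O
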